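**Retrosynthetic overview**
- The allyl group is made last: the target comes from a benzylic bromide and a vinyl Grignard reagent, and the bromide from the aryl ester by reduction and bromination. The ester stands in for the allyl group during the oxidation.
- The only ring formed is the dioxane ring, closed onto the ready-made benzene ring by making the O1–C2 bond in place of a C2–H bond (DDQ hydride abstraction, capture by the phenol).
- The cyclisation substrate comes from a Mitsunobu etherification (O4–C3 bond, inversion) of methyl 3,4-dihydroxybenzoate with an (S)-1-arylpropan-2-ol. That alcohol comes from the aryl Grignard reagent and (S)-propylene oxide.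
- Feature on which the strategy rests: with the hetero ring numbered O1–C2–C3–O4 and fused at C4a/C8a, C2 is a benzylic carbon of the 3,4,5-trimethoxyphenyl ring and lies six atoms from phenol oxygen O1 (O1–C8a–C4a–O4–C3–C2). A C2–H bond can therefore be exchanged for the O1–C2 bond, and the chiral-pool stereocentre C3 directs C2.

Key step: step 3

Remark: the dioxane ring is numbered O1–C2(aryl)–C3(methyl)–O4 throughout, O1 sitting on the arene carbon meta to the allyl (or ester) carbon C7. With this numbering the target is (2R,3R), which is the trans isomer. The starting materials, including vinylmagnesium bromide solution, are taken to be commercial.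

**Step 1**
Reactants: 1 5-bromo-1,2,3-trimethoxybenzene; 2 (S)-propylene oxide
Product: 4 (S)-1-(3,4,5-trimethoxyphenyl)propan-2-ol, via aryl Grignard reagent 3 (not isolated)
Conditions: Mg, I2 (cat.), THF, 50 °C; then CuI (10 mol %), 2, −30 → 0 °C; 1 M HCl
Reagents that add atoms: magnesium, [Mg] (held in intermediate 3 only, lost on work-up)
Why: Copper-catalysed opening of a terminal epoxide by an aryl Grignard reagent takes place by SN2 at the unsubstituted CH2, so the stereocentre of 2 is not touched and appears in 4 as (S).

**Step 2**
Reactants: 4 (S)-1-(3,4,5-trimethoxyphenyl)propan-2-ol; 5 methyl 3,4-dihydroxybenzoate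
Product: 6 methyl 3-hydroxy-4-{[(2R)-1-(3,4,5-trimethoxyphenyl)propan-2-yl]oxy}benzoate
Conditions: PPh3, DIAD (slow addition), 5 (1.5 equiv), THF, 0 °C → rt
Reagents that add atoms: none
Why: Mitsunobu etherification: the 4-OH of 5, para to the ester, is the more acidic phenol and is the one deprotonated by the betaine, and its phenoxide displaces the oxyphosphonium group of 4 by SN2 with inversion to give the (R)-ether, while the excess of 5 and slow addition of DIAD hold back double alkylation.

**Step 3**
Reactants: 6 methyl 3-hydroxy-4-{[(2R)-1-(3,4,5-trimethoxyphenyl)propan-2-yl]oxy}benzoate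
Product: 7 methyl (2R,3R)-3-methyl-2-(3,4,5-trimethoxyphenyl)-2,3-dihydro-1,4-benzodioxine-7-carboxylate
Conditions: DDQ (1.5 equiv), powdered 4 Å MS, ClCH2CH2Cl, N2, dark, rt → 70 °C; aq NaHCO3
Reagents that add atoms: none
Why: Proposed new method: DDQ should bind the electron-rich trimethoxyphenyl ring as a donor–acceptor complex and then remove the C2 hydrogen as hydride (in one step or by electron, proton and electron transfer), leaving a C2 benzylic cation that the 4-methoxy group stabilises in its quinoidal oxocarbenium form, after which phenol oxygen O1 adds to C2 and gives its proton to the reduced quinone. The closest known reaction type is the DDQ-mediated dehydrogenative cyclisation of 2-(3-arylpropyl)phenols to flavans and of 2-cinnamylphenols to flavenes; not yet shown are a substrate with an aryloxy group next to the reacting CH2 and the closure of a 1,4-dioxane ring, and since that oxygen and the two meta methoxy groups make the cation poorer than in the known cases, warming is provided for. The dioxane ring (O1–C2–C3–O4–C4a–C8a) closes in a 6-exo-trig mode, because the C2=aryl π-system of the cation stays outside the new ring. The new stereocentre C2 is controlled by the C3 stereocentre: to avoid allylic strain with the ortho hydrogens of the aryl ring the cation places C3–H rather than the C3 methyl in the aryl plane, O1 comes from the face that holds O4, and the half-chair so formed has methyl and aryl trans and pseudo-equatorial, (2R,3R), which is also the more stable isomer. The step needs site selectivity for C2–H, and the substrate secures it: C2 is the only benzylic CH2 on an electron-rich ring, the ester makes the phenol ring a poor donor, the DDQ-sensitive allyl group is not yet there, and molecular sieves keep water from the cation.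

**Step 4**
Reactants: 7 methyl (2R,3R)-3-methyl-2-(3,4,5-trimethoxyphenyl)-2,3-dihydro-1,4-benzodioxine-7-carboxylate
Product: 8 [(2R,3R)-3-methyl-2-(3,4,5-trimethoxyphenyl)-2,3-dihydro-1,4-benzodioxin-7-yl]methanol
Conditions: LiAlH4, THF, 0 °C; H2O, aq NaOH
Reagents that add atoms: none
Why: Hydride reduction of the aryl ester to the primary benzylic alcohol; the aryl and benzylic ethers and both stereocentres are inert to LiAlH4.

**Step 5**
Reactants: 8 [(2R,3R)-3-methyl-2-(3,4,5-trimethoxyphenyl)-2,3-dihydro-1,4-benzodioxin-7-yl]methanol
Product: 9 (2R,3R)-7-(bromomethyl)-3-methyl-2-(3,4,5-trimethoxyphenyl)-2,3-dihydro-1,4-benzodioxine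
Conditions: CBr4, PPh3, CH2Cl2, 0 °C; short silica plug, used at once
Reagents that add atoms: carbon tetrabromide, BrC(Br)(Br)Br
Why: Appel bromination turns the primary benzylic alcohol into the bromide under neutral conditions, so that no HBr is present to ionise the benzylic C2–O1 ether.

**Step 6**
Reactants: 9 (2R,3R)-7-(bromomethyl)-3-methyl-2-(3,4,5-trimethoxyphenyl)-2,3-dihydro-1,4-benzodioxine; 10 vinylmagnesium bromide
Product: 11 (2R,3R)-3-methyl-7-(prop-2-en-1-yl)-2-(3,4,5-trimethoxyphenyl)-2,3-dihydro-1,4-benzodioxine
Conditions: 10 (1.5 equiv), CuI (10 mol %), THF, −20 → 0 °C; aq NH4Cl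
Reagents that add atoms: none
Why: Copper-catalysed sp3–sp2 coupling of a benzylic bromide with a vinyl Grignard reagent (Kochi-type substitution through a vinylcopper species) joins the vinyl group to the benzylic CH2 and so completes the allyl group at low temperature, where the double bond should not move into conjugation.

**Compound list**
1 | 5-bromo-1,2,3-trimethoxybenzene | COc1cc(Br)cc(OC)c1OC | starting material
2 | (S)-propylene oxide | C[C@H]1CO1 | starting material
3 | (3,4,5-trimethoxyphenyl)magnesium bromide (not isolated) | COc1cc([Mg]Br)cc(OC)c1OC | intermediate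
4 | (S)-1-(3,4,5-trimethoxyphenyl)propan-2-ol | C[C@H](O)Cc1cc(OC)c(OC)c(OC)c1 | intermediate
5 | methyl 3,4-dihydroxybenzoate | COC(=O)c1ccc(O)c(O)c1 | starting material
6 | methyl 3-hydroxy-4-{[(2R)-1-(3,4,5-trimethoxyphenyl)propan-2-yl]oxy}benzoate | COC(=O)c1ccc(O[C@H](C)Cc2cc(OC)c(OC)c(OC)c2)c(O)c1 | intermediate
7 | methyl (2R,3R)-3-methyl-2-(3,4,5-trimethoxyphenyl)-2,3-dihydro-1,4-benzodioxine-7-carboxylate | COC(=O)c1ccc2c(c1)O[C@H](c1cc(OC)c(OC)c(OC)c1)[C@@H](C)O2 | intermediate
8 | [(2R,3R)-3-methyl-2-(3,4,5-trimethoxyphenyl)-2,3-dihydro-1,4-benzodioxin-7-yl]methanol | OCc1ccc2c(c1)O[C@H](c1cc(OC)c(OC)c(OC)c1)[C@@H](C)O2 | intermediate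
9 | (2R,3R)-7-(bromomethyl)-3-methyl-2-(3,4,5-trimethoxyphenyl)-2,3-dihydro-1,4-benzodioxine | BrCc1ccc2c(c1)O[C@H](c1cc(OC)c(OC)c(OC)c1)[C@@H](C)O2 | intermediate
10 | vinylmagnesium bromide | C=C[Mg]Br | starting material
11 | (2R,3R)-3-methyl-7-(prop-2-en-1-yl)-2-(3,4,5-trimethoxyphenyl)-2,3-dihydro-1,4-benzodioxine | C=CCc1ccc2c(c1)O[C@H](c1cc(OC)c(OC)c(OC)c1)[C@@H](C)O2 | target

**Total step count:** 6
**Longest linear sequence:** 6 steps (1 → 4 → 6 → 7 → 8 → 9 → 11)

**Steps most likely to fail**

1. Step 3 (bears the label "Proposed new method:").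
- Hydride transfer from C2 may be too slow, because the aryloxy group on C3 and the twisted 4-methoxy group stabilise the cation less than in the flavan cases.
- The cation may lose the C3 proton to an enol ether that DDQ degrades further.
- Traces of water may capture the cation, followed by over-oxidation to the aryl ketone.
- The product may be oxidised further at its C2–H.
- Trans selectivity may be incomplete, since the C2–O1 bond is not expected to ionise reversibly under neutral DDQ conditions.

Fallback (known chemistry): the same C2 cation is reached by acid ionisation of a C2 alcohol, where ring closure is reversible and under thermodynamic control. The fallback sets out from 5 and Grignard reagent 3 and comes back to the route at 7. Ethyl (S)-lactate is converted with MeNHOMe·HCl and i-PrMgCl (THF, −20 °C) into (S)-2-hydroxy-N-methoxy-N-methylpropanamide F1. Mitsunobu reaction of F1 with 5 (PPh3, DIAD, THF), again at the more acidic 4-OH and with inversion, should give methyl 3-hydroxy-4-{[(2R)-1-[methoxy(methyl)amino]-1-oxopropan-2-yl]oxy}benzoate F2. After deprotonation of the phenol with one equivalent of i-PrMgCl, reagent 3 should add to the Weinreb amide only (THF, −20 °C) and give methyl 3-hydroxy-4-{[(2R)-1-oxo-1-(3,4,5-trimethoxyphenyl)propan-2-yl]oxy}benzoate F3. Reduction with NaBH4 (MeOH, 0 °C) should then give methyl 3-hydroxy-4-{[(2R)-1-hydroxy-1-(3,4,5-trimethoxyphenyl)propan-2-yl]oxy}benzoate F4 as a mixture of carbinol epimers, which does not matter. BF3·OEt2 in CH2Cl2 (0 °C → rt) ionises the benzylic alcohol and the phenol closes the ring to trans 7. This is the SN1 cyclodehydration long used for 2-aryl-3-methyl-1,4-benzodioxanes.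

2. Step 2. Etherification may occur at the 3-OH or at both phenol oxygens, and the activated secondary oxyphosphonium salt may eliminate to the propenylarene.

Fallback: the place of O1 is held by a bromine atom until the ether is made, so that only one phenol is present. The fallback sets out from 4 and comes back at 6. Mitsunobu reaction of 4 with commercial methyl 3-bromo-4-hydroxybenzoate (PPh3, DIAD, THF) should give methyl 3-bromo-4-{[(2R)-1-(3,4,5-trimethoxyphenyl)propan-2-yl]oxy}benzoate F5. Miyaura borylation (B2pin2, Pd(dppf)Cl2, KOAc, dioxane, 90 °C) should give methyl 3-(4,4,5,5-tetramethyl-1,3,2-dioxaborolan-2-yl)-4-{[(2R)-1-(3,4,5-trimethoxyphenyl)propan-2-yl]oxy}benzoate F6. Oxidation of the C–B bond with NaBO3·4H2O (THF/H2O, rt) leaves the ester intact and gives phenol 6.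

3. Step 6. Bromine–magnesium exchange may lead to Wurtz-type homocoupling of the electron-rich benzylic bromide to a bibenzyl, and basic magnesium species may move the new double bond into conjugation with the arene.

Fallback: the Grignard/copper substitution is replaced by a neutral palladium-catalysed cross-coupling. It sets out from 9 and comes back at 11: Stille coupling of 9 with tributyl(vinyl)stannane (Pd(PPh3)4, THF, 65 °C), a known route from benzylic bromides to allylarenes that uses no strongly basic organometallic reagent.

**Further compounds**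
F1 | step 3 | (S)-2-hydroxy-N-methoxy-N-methylpropanamide | C[C@H](O)C(=O)N(C)OC
F2 | step 3 | methyl 3-hydroxy-4-{[(2R)-1-[methoxy(methyl)amino]-1-oxopropan-2-yl]oxy}benzoate | COC(=O)c1ccc(O[C@H](C)C(=O)N(C)OC)c(O)c1
F3 | step 3 | methyl 3-hydroxy-4-{[(2R)-1-oxo-1-(3,4,5-trimethoxyphenyl)propan-2-yl]oxy}benzoate | COC(=O)c1ccc(O[C@H](C)C(=O)c2cc(OC)c(OC)c(OC)c2)c(O)c1
F4 | step 3 | methyl 3-hydroxy-4-{[(2R)-1-hydroxy-1-(3,4,5-trimethoxyphenyl)propan-2-yl]oxy}benzoate (both carbinol epimers) | COC(=O)c1ccc(O[C@H](C)C(O)c2cc(OC)c(OC)c(OC)c2)c(O)c1
F5 | step 2 | methyl 3-bromo-4-{[(2R)-1-(3,4,5-trimethoxyphenyl)propan-2-yl]oxy}benzoate | COC(=O)c1ccc(O[C@H](C)Cc2cc(OC)c(OC)c(OC)c2)c(Br)c1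
F6 | step 2 | methyl 3-(4,4,5,5-tetramethyl-1,3,2-dioxaborolan-2-yl)-4-{[(2R)-1-(3,4,5-trimethoxyphenyl)propan-2-yl]oxy}benzoate | COC(=O)c1ccc(O[C@H](C)Cc2cc(OC)c(OC)c(OC)c2)c(B2OC(C)(C)C(C)(C)O2)c1
F0 | step 6 | none | none
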